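**Retrosynthetic overview**

- The acetate, the free acid and the diene side chain are put on last; the diene comes from a C12 aldehyde by two Wittig olefinations.
- The C7=C8–C17 enoate and the C6 oxygen come from a C8 ketone: kinetic C7 enol triflate, Pd-catalysed methoxycarbonylation, allylic oxidation at C6 and hydride delivery anti to the axial methyl groups.
- Ring A is opened at C3–C4 and C4 is tied back to C7, which turns the decalone into a 4-allyl nopinone carrying the C9 acetate arm.
- The strategy rests on ring B: C5–C10 with the C10 methyl, the C5–C4 bond to the gem-dimethyl carbon and the C8 oxygen are the six-membered ring of (−)-verbenone once its C4–C7 cyclobutane bond is cut. The bridgehead C7 cannot enolise, so C9 is functionalised first without a regiochemical problem.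
- Order of ring formation: ring B is present from the start; ring A is closed in the key step.

Key step: step 5

Remark: labdane numbering (C1–C20) is used for every intermediate; commercial (1S)-(−)-verbenone is assumed to be of high enantiomeric purity, because its C5 is the only source of absolute configuration.

**Route**

Step 1
Reactants: 1 (1S,5S)-(−)-verbenone; 2 allylmagnesium bromide
Product: 4 4-allyl-4,6,6-trimethylbicyclo[3.1.1]heptan-2-one (allyl anti to the CMe2 bridge), via silyl enol ether 3 (not isolated)
Conditions: CuBr·SMe2 (1.2 equiv), CH2=CHCH2MgBr (2.4 equiv), Me3SiCl, THF, −78 °C; then 1 M HCl, 0 °C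
Reagents that add atoms: allylmagnesium bromide, C=CC[Mg]Br
Why: Me3SiCl-accelerated conjugate addition of the preformed diallylcuprate to the β,β-disubstituted enone should outrun 1,2-addition, and the reagent enters from the face opposite the gem-dimethyl bridge, which sets C10 with the allyl group anti to that bridge.

Step 2
Reactants: 4 4-allyl-4,6,6-trimethylbicyclo[3.1.1]heptan-2-one; 5 methyl glyoxylate
Product: 7 methyl 2-(4-allyl-4,6,6-trimethyl-2-oxobicyclo[3.1.1]heptan-3-yl)-2-hydroxyacetate (mixture of epimers at C9 and C11), via lithium enolate 6 (not isolated)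
Conditions: LiN(iPr)2, THF, −78 °C; methyl glyoxylate (toluene solution), −78 °C; AcOH quench
Reagents that add atoms: methyl glyoxylate, COC(=O)C=O
Why: The bridgehead C7 cannot enolise, so only the C8=C9 enolate forms and it adds to the very electrophilic aldehyde in a directed aldol reaction; the two new stereocentres are left uncontrolled because step 3 removes both.

Step 3
Reactants: 7 methyl 2-(4-allyl-4,6,6-trimethyl-2-oxobicyclo[3.1.1]heptan-3-yl)-2-hydroxyacetate
Product: 9 methyl 2-(4-allyl-4,6,6-trimethyl-2-oxobicyclo[3.1.1]heptan-3-ylidene)acetate (either alkene geometry), via mesylate 8 (not isolated)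
Conditions: MsCl, Et3N (excess), CH2Cl2, 0 °C to rt
Reagents that add atoms: none
Why: Mesylation of the α-hydroxy ester followed by base-induced β-elimination (E1cB, the C9 hydrogen being α to the ketone) should give the alkylidene keto ester, and both alkene geometries serve in step 4.

Step 4
Reactants: 9 methyl 2-(4-allyl-4,6,6-trimethyl-2-oxobicyclo[3.1.1]heptan-3-ylidene)acetate
Product: 10 methyl 2-(4-allyl-4,6,6-trimethyl-2-oxobicyclo[3.1.1]heptan-3-yl)acetate (CH2CO2Me on the face of the CMe2 bridge; cis to the C10 methyl; trans to the allyl group)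
Conditions: Zn dust, AcOH, rt
Reagents that add atoms: none
Why: Zn in AcOH reduces the 2-ene-1,4-dicarbonyl unit (dissolving-metal conjugate reduction) without touching the terminal alkene, and protonation of the enol at C9 from the face away from the gem-dimethyl bridge should place the acetate arm cis to the C10 methyl; should the epimer form, C9 stays epimerisable beside the C8 ketone after step 5, where the wanted configuration is the equatorial one.

Step 5
Reactants: 10 methyl 2-(4-allyl-4,6,6-trimethyl-2-oxobicyclo[3.1.1]heptan-3-yl)acetate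
Product: 12 methyl 2-(7-chloro-5,5,8a-trimethyl-2-oxodecahydronaphthalen-1-yl)acetate (trans-decalin; C2 chloride expected equatorial), via trichlorotitanium enolate 11 (not isolated)
Conditions: TiCl4 (2.5 equiv), CH2Cl2, −78 to 0 °C; then ice-water
Reagents that add atoms: titanium tetrachloride, Cl[Ti](Cl)(Cl)Cl
Why: Proposed new method: TiCl4 binds the C8 ketone and the strained C4–C7 bond, the Cα–Cβ bond of the ketone that lies nearly parallel to the carbonyl π system, should ionise to the C7=C8 trichlorotitanium enolate and a tertiary cation at C4; the closest known reactions are the Lewis-acid opening of nopinones to p-menthane cations and chloride-terminated cation–olefin (Prins-type) cyclisation, which have not been joined in one operation on this substrate class. The terminal carbon C3 of the allyl group on C10 then adds to C4 and closes ring A in the 6-endo mode, and chloride traps the secondary C2 cation. The trans ring fusion is not made here but inherited, because C5 and C10 are fixed in 10 and hold C4 and C1 on opposite faces of ring B. The one new stereocentre, C2, should carry an equatorial chloride by anti addition across the alkene, and it is of no consequence since step 6 removes it. The step needs C4–C7 rather than C4–C5 cleavage, secured because only C7 is α to the carbonyl, and 6-endo rather than 5-exo capture, secured by Markovnikov formation of a secondary instead of a primary cation. Proton loss or chloride capture at C4 is reversible in the presence of TiCl4 and HCl and returns material to the cation.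

Step 6
Reactants: 12 methyl 2-(7-chloro-5,5,8a-trimethyl-2-oxodecahydronaphthalen-1-yl)acetate
Product: 13 methyl 2-(5,5,8a-trimethyl-2-oxodecahydronaphthalen-1-yl)acetate
Conditions: Bu3SnH, AIBN (cat.), toluene, 110 °C
Reagents that add atoms: none
Why: Radical chain dehalogenation (the stannyl radical abstracts chlorine and the secondary C2 radical takes hydrogen from Bu3SnH) removes the stereocentre made in step 5, and ketone and ester are inert.

Step 7
Reactants: 13 methyl 2-(5,5,8a-trimethyl-2-oxodecahydronaphthalen-1-yl)acetate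
Product: 14 N-methoxy-N-methyl-2-(5,5,8a-trimethyl-2-oxodecahydronaphthalen-1-yl)acetamide
Conditions: MeNH(OMe)·HCl, AlMe3, CH2Cl2, 0 °C to rt; then 1 M HCl
Reagents that add atoms: N,O-dimethylhydroxylamine hydrochloride, CNOC.Cl
Why: The aluminium amide made from AlMe3 and the amine salt converts the unhindered methyl ester into the N-methoxy-N-methylamide (ester aminolysis) and leaves the hindered C8 ketone alone, which gives C12 a carbonyl group that can later be reduced beside the C17 ester.

Step 8
Reactants: 14 N-methoxy-N-methyl-2-(5,5,8a-trimethyl-2-oxodecahydronaphthalen-1-yl)acetamide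
Product: 16 1-[2-(methoxy(methyl)amino)-2-oxoethyl]-5,5,8a-trimethyl-1,4,4a,5,6,7,8,8a-octahydronaphthalen-2-yl trifluoromethanesulfonate, via lithium enolate 15 (not isolated)
Conditions: LiN(iPr)2, THF, −78 °C; PhNTf2, −78 to 0 °C; then H2O
Reagents that add atoms: N-phenylbis(trifluoromethanesulfonimide), O=S(=O)(N(c1ccccc1)S(=O)(=O)C(F)(F)F)C(F)(F)F
Why: Kinetic deprotonation removes a proton from the unhindered C7 methylene and not from the C9 methine beside quaternary C10, and O-sulfonylation of the enolate fixes the C7=C8 double bond as the enol triflate.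

Step 9
Reactants: 16 the C7=C8 enol triflate
Product: 17 methyl 1-[2-(methoxy(methyl)amino)-2-oxoethyl]-5,5,8a-trimethyl-1,4,4a,5,6,7,8,8a-octahydronaphthalene-2-carboxylate
Conditions: Pd(OAc)2 (cat.), PPh3, Et3N, CO (1 atm), MeOH–DMF, 60 °C
Reagents that add atoms: carbon monoxide, [C-]#[O+]; methanol, CO
Why: Zerovalent palladium formed in situ inserts into the C8–OTf bond, CO insertion gives the acylpalladium species and methanolysis releases the α,β-unsaturated ester (alkoxycarbonylation of an enol triflate), which installs C17 with the C7=C8 double bond in place.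

Step 10
Reactants: 17 the C7=C8 methyl enoate
Product: 18 methyl 1-[2-(methoxy(methyl)amino)-2-oxoethyl]-5,5,8a-trimethyl-4-oxo-1,4,4a,5,6,7,8,8a-octahydronaphthalene-2-carboxylate (C6 ketone)
Conditions: CrO3, 3,5-dimethylpyrazole, CH2Cl2, −20 °C
Reagents that add atoms: chromium trioxide, O=[Cr](=O)=O
Why: Allylic oxidation with the CrO3–3,5-dimethylpyrazole complex converts C6, the only allylic methylene of the enoate, into the conjugated ketone, whereas the C9 methine cannot give an enone and is shielded by C10.

Step 11
Reactants: 18 the 6-oxo enoate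
Product: 19 methyl 4-hydroxy-1-[2-(methoxy(methyl)amino)-2-oxoethyl]-5,5,8a-trimethyl-1,4,4a,5,6,7,8,8a-octahydronaphthalene-2-carboxylate (C6 hydroxyl axial; cis to the C10 methyl)
Conditions: NaBH4, CeCl3·7H2O, MeOH, −40 to 0 °C
Reagents that add atoms: none
Why: Luche reduction gives 1,2-reduction of the enone only, and hydride reaches C6 from the face opposite the axial methyl groups on C4 and C10, so the new hydroxyl should be axial and cis to the C10 methyl as the target requires.

Step 12
Reactants: 19 the 6-hydroxy amide ester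
Product: 20 methyl 4-hydroxy-5,5,8a-trimethyl-1-(2-oxoethyl)-1,4,4a,5,6,7,8,8a-octahydronaphthalene-2-carboxylate
Conditions: Cp2Zr(H)Cl (3 equiv), THF, rt; then H2O
Reagents that add atoms: none
Why: Cp2Zr(H)Cl reduces the tertiary N-methoxy-N-methylamide to the aldehyde and does not reduce esters, one further equivalent being consumed by the free hydroxyl group.

Step 13
Reactants: 20 the C12 aldehyde; 21 2-(triphenylphosphoranylidene)propanal
Product: 22 methyl 4-hydroxy-5,5,8a-trimethyl-1-[(2E)-3-methyl-4-oxobut-2-en-1-yl]-1,4,4a,5,6,7,8,8a-octahydronaphthalene-2-carboxylate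
Conditions: toluene, 80 °C
Reagents that add atoms: 2-(triphenylphosphoranylidene)propanal, CC(C=O)=P(c1ccccc1)(c1ccccc1)c1ccccc1
Why: Wittig olefination with the formyl-stabilised ylide is E-selective and should give the trisubstituted (E)-enal, whose conjugated and α-branched aldehyde reacts far more slowly with the ylide than the saturated aldehyde does.

Step 14
Reactants: 22 the (E)-enal
Product: 23 methyl 6-hydroxylabda-7,12E,14-trien-17-oate
Conditions: Ph3PCH3Br, KOtBu (3 equiv each), THF, 0 °C to rt
Reagents that add atoms: methyltriphenylphosphonium bromide, C[P+](c1ccccc1)(c1ccccc1)c1ccccc1.[Br-]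
Why: Wittig methylenation of the enal completes the (E)-1,3-diene, with excess ylide covering deprotonation of the C6 hydroxyl, and the hindered conjugated ester does not react.

Step 15
Reactants: 23 methyl 6-hydroxylabda-7,12E,14-trien-17-oate
Product: 24 6-hydroxylabda-7,12E,14-trien-17-oic acid
Conditions: LiOH·H2O, THF–MeOH–H2O, 50 °C; then 1 M HCl to pH 3, 0 °C
Reagents that add atoms: lithium hydroxide monohydrate, [Li+].[OH-].O
Why: Saponification of the methyl ester by hydroxide should leave the diene and the allylic alcohol untouched, and careful cold acidification frees the acid.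

Step 16
Reactants: 24 6-hydroxylabda-7,12E,14-trien-17-oic acid
Product: 26 (5R,6S,9S,10S)-6-acetoxylabda-7,12E,14-trien-17-oic acid (CNP0294871.1), via mixed anhydride 25 (not isolated)
Conditions: Ac2O, DMAP, pyridine, rt to 40 °C; then aq. NaHCO3–THF; then dilute HCl
Reagents that add atoms: acetic anhydride, CC(=O)OC(C)=O
Why: DMAP-catalysed acylation esterifies the hindered axial C6 hydroxyl, and the acetic mixed anhydride that forms at C17 is hydrolysed by mild aqueous base without loss of the acetate.

**Compound list**

1 | (1S,5S)-(−)-verbenone | CC1=CC(=O)[C@H]2C[C@@H]1C2(C)C | starting material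
2 | allylmagnesium bromide | C=CC[Mg]Br | starting material
3 | [(4-allyl-4,6,6-trimethylbicyclo[3.1.1]hept-2-en-2-yl)oxy]trimethylsilane, allyl anti to the CMe2 bridge | C1=C(O[Si](C)(C)C)[C@H]2C[C@H](C2(C)C)[C@@]1(C)CC=C | intermediate (not isolated)
4 | 4-allyl-4,6,6-trimethylbicyclo[3.1.1]heptan-2-one, allyl anti to the CMe2 bridge | C1C(=O)[C@H]2C[C@H](C2(C)C)[C@@]1(C)CC=C | intermediate
5 | methyl glyoxylate | COC(=O)C=O | starting material
6 | lithium C8=C9 enolate of 4 | C1=C(O[Li])[C@H]2C[C@H](C2(C)C)[C@@]1(C)CC=C | intermediate (not isolated)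
7 | methyl 2-(4-allyl-4,6,6-trimethyl-2-oxobicyclo[3.1.1]heptan-3-yl)-2-hydroxyacetate, epimer mixture at C9 and C11 | COC(=O)C(O)C1C(=O)[C@H]2C[C@H](C2(C)C)[C@@]1(C)CC=C | intermediate
8 | methyl 2-(4-allyl-4,6,6-trimethyl-2-oxobicyclo[3.1.1]heptan-3-yl)-2-(methylsulfonyloxy)acetate | COC(=O)C(OS(C)(=O)=O)C1C(=O)[C@H]2C[C@H](C2(C)C)[C@@]1(C)CC=C | intermediate (not isolated)
9 | methyl 2-(4-allyl-4,6,6-trimethyl-2-oxobicyclo[3.1.1]heptan-3-ylidene)acetate, either alkene geometry | COC(=O)C=C1C(=O)[C@H]2C[C@H](C2(C)C)[C@@]1(C)CC=C | intermediate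
10 | methyl 2-(4-allyl-4,6,6-trimethyl-2-oxobicyclo[3.1.1]heptan-3-yl)acetate, acetate arm cis to the C10 methyl and on the bridge face | COC(=O)C[C@@H]1C(=O)[C@H]2C[C@H](C2(C)C)[C@@]1(C)CC=C | intermediate (key-step precursor)
11 | trichlorotitanium C7=C8 enolate of 12 | COC(=O)C[C@@H]1C(O[Ti](Cl)(Cl)Cl)=CC[C@@H]2C(C)(C)C[C@@H](Cl)C[C@@]12C | intermediate (not isolated)
12 | methyl 2-(7-chloro-5,5,8a-trimethyl-2-oxodecahydronaphthalen-1-yl)acetate, trans-fused, equatorial C2 chloride drawn | COC(=O)C[C@@H]1C(=O)CC[C@@H]2C(C)(C)C[C@@H](Cl)C[C@@]12C | intermediate (key-step product)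
13 | methyl 2-(5,5,8a-trimethyl-2-oxodecahydronaphthalen-1-yl)acetate | COC(=O)C[C@@H]1C(=O)CC[C@@H]2C(C)(C)CCC[C@@]12C | intermediate
14 | N-methoxy-N-methyl-2-(5,5,8a-trimethyl-2-oxodecahydronaphthalen-1-yl)acetamide | CON(C)C(=O)C[C@@H]1C(=O)CC[C@@H]2C(C)(C)CCC[C@@]12C | intermediate
15 | lithium C7=C8 enolate of 14 | CON(C)C(=O)C[C@@H]1C(O[Li])=CC[C@@H]2C(C)(C)CCC[C@@]12C | intermediate (not isolated)
16 | 1-[2-(methoxy(methyl)amino)-2-oxoethyl]-5,5,8a-trimethyl-1,4,4a,5,6,7,8,8a-octahydronaphthalen-2-yl trifluoromethanesulfonate | CON(C)C(=O)C[C@@H]1C(OS(=O)(=O)C(F)(F)F)=CC[C@@H]2C(C)(C)CCC[C@@]12C | intermediate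
17 | methyl 1-[2-(methoxy(methyl)amino)-2-oxoethyl]-5,5,8a-trimethyl-1,4,4a,5,6,7,8,8a-octahydronaphthalene-2-carboxylate | CON(C)C(=O)C[C@@H]1C(C(=O)OC)=CC[C@@H]2C(C)(C)CCC[C@@]12C | intermediate
18 | methyl 1-[2-(methoxy(methyl)amino)-2-oxoethyl]-5,5,8a-trimethyl-4-oxo-1,4,4a,5,6,7,8,8a-octahydronaphthalene-2-carboxylate | CON(C)C(=O)C[C@@H]1C(C(=O)OC)=CC(=O)[C@@H]2C(C)(C)CCC[C@@]12C | intermediate
19 | methyl 4-hydroxy-1-[2-(methoxy(methyl)amino)-2-oxoethyl]-5,5,8a-trimethyl-1,4,4a,5,6,7,8,8a-octahydronaphthalene-2-carboxylate, C6 hydroxyl cis to the C10 methyl | CON(C)C(=O)C[C@@H]1C(C(=O)OC)=C[C@H](O)[C@@H]2C(C)(C)CCC[C@@]12C | intermediate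
20 | methyl 4-hydroxy-5,5,8a-trimethyl-1-(2-oxoethyl)-1,4,4a,5,6,7,8,8a-octahydronaphthalene-2-carboxylate | O=CC[C@@H]1C(C(=O)OC)=C[C@H](O)[C@@H]2C(C)(C)CCC[C@@]12C | intermediate
21 | 2-(triphenylphosphoranylidene)propanal | CC(C=O)=P(c1ccccc1)(c1ccccc1)c1ccccc1 | starting material
22 | methyl 4-hydroxy-5,5,8a-trimethyl-1-[(2E)-3-methyl-4-oxobut-2-en-1-yl]-1,4,4a,5,6,7,8,8a-octahydronaphthalene-2-carboxylate | O=C/C(C)=C/C[C@@H]1C(C(=O)OC)=C[C@H](O)[C@@H]2C(C)(C)CCC[C@@]12C | intermediate
23 | methyl 6-hydroxylabda-7,12E,14-trien-17-oate | C=C/C(C)=C/C[C@@H]1C(C(=O)OC)=C[C@H](O)[C@@H]2C(C)(C)CCC[C@@]12C | intermediate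
24 | 6-hydroxylabda-7,12E,14-trien-17-oic acid | C=C/C(C)=C/C[C@@H]1C(C(=O)O)=C[C@H](O)[C@@H]2C(C)(C)CCC[C@@]12C | intermediate
25 | acetic 6-acetoxylabda-7,12E,14-trien-17-oic anhydride | C=C/C(C)=C/C[C@@H]1C(C(=O)OC(C)=O)=C[C@H](OC(C)=O)[C@@H]2C(C)(C)CCC[C@@]12C | intermediate (not isolated)
26 | (5R,6S,9S,10S)-6-acetoxylabda-7,12E,14-trien-17-oic acid; C10 methyl, C9 side chain and C6 acetoxy on one face, H-5 on the other | C=C/C(C)=C/C[C@@H]1C(C(=O)O)=C[C@H](OC(C)=O)[C@@H]2C(C)(C)CCC[C@@]12C | target

**Step count and risk**

Total step count: 16.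
Longest linear sequence: 16 steps, from 1 to 26.

Steps most likely to fail:

Step 5. Ionisation of the C4–C7 bond may be slower than Prins-type attack of the allyl group on the TiCl4-activated C8 ketone, or the tertiary cation may be drained by proton loss before the unactivated vinyl group captures it. The fallback separates the two events and uses known chemistry. It sets out from 10, which is opened with BF3·OEt2, Zn(OAc)2 and Ac2O (the established nopinone cleavage) to methyl 2-[2-acetoxy-5-(2-acetoxypropan-2-yl)-6-allyl-6-methylcyclohex-2-en-1-yl]acetate F1, in which the ketone is masked as the C7=C8 enol acetate and can no longer compete. SnCl4 in CH2Cl2 at −78 °C then ionises the tertiary acetate and the cation–olefin cyclisation with chloride capture should give methyl 2-(2-acetoxy-7-chloro-5,5,8a-trimethyl-1,4,4a,5,6,7,8,8a-octahydronaphthalen-1-yl)acetate F2. K2CO3 in MeOH cleaves the enol acetate and the route is rejoined at 12.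

Step 10. Oxidation of the electron-poor alkene may be sluggish, hydrogen abstraction may occur at the C9 methine, or the product may be over-oxidised. The fallback replaces chromium oxidation by radical halogenation and oxygen transfer. It sets out from 17, where Wohl–Ziegler bromination (NBS, AIBN, PhCF3, 80 °C) at the γ-position of the enoate should give methyl 4-bromo-1-[2-(methoxy(methyl)amino)-2-oxoethyl]-5,5,8a-trimethyl-1,4,4a,5,6,7,8,8a-octahydronaphthalene-2-carboxylate F3 as a mixture of C6 epimers. Kornblum oxidation (AgBF4, DMSO; then Et3N) converts both epimers into the ketone and the route is rejoined at 18.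

Step 1. Direct 1,2-addition of the allyl metal to the carbonyl may compete with conjugate addition to the hindered β,β-disubstituted enone. The fallback turns the 1,2-adduct into the wanted product. It sets out from 1, which is treated with CH2=CHCH2MgBr alone (THF, −78 °C) to give 2-allyl-4,6,6-trimethylbicyclo[3.1.1]hept-3-en-2-ol F4 with the allyl group anti to the bridge. Anionic oxy-Cope rearrangement (KH, 18-crown-6, THF) moves the allyl group suprafacially from C8 to C10 on the same face and gives the enolate of the conjugate adduct; protonation rejoins the route at 4.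

**Further compounds**

F1 | step 5 | methyl 2-[2-acetoxy-5-(2-acetoxypropan-2-yl)-6-allyl-6-methylcyclohex-2-en-1-yl]acetate | COC(=O)C[C@@H]1C(OC(C)=O)=CC[C@H](C(C)(C)OC(C)=O)[C@@]1(C)CC=C
F2 | step 5 | methyl 2-(2-acetoxy-7-chloro-5,5,8a-trimethyl-1,4,4a,5,6,7,8,8a-octahydronaphthalen-1-yl)acetate | COC(=O)C[C@@H]1C(OC(C)=O)=CC[C@@H]2C(C)(C)C[C@@H](Cl)C[C@@]12C
F3 | step 10 | methyl 4-bromo-1-[2-(methoxy(methyl)amino)-2-oxoethyl]-5,5,8a-trimethyl-1,4,4a,5,6,7,8,8a-octahydronaphthalene-2-carboxylate | CON(C)C(=O)C[C@@H]1C(C(=O)OC)=CC(Br)[C@@H]2C(C)(C)CCC[C@@]12C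
F4 | step 1 | 2-allyl-4,6,6-trimethylbicyclo[3.1.1]hept-3-en-2-ol, allyl anti to the CMe2 bridge | CC1=C[C@@](O)(CC=C)[C@H]2C[C@@H]1C2(C)C
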